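The readings come from a simulation from invented constants, noise included.

**Reading time.** For the reading at 20 min I had to say what would stand in the winter flask, followed so far to 90.0 s, with noon, followed to 8.00 min, as the longer run beside it.

| flask | left-handed substrate | right-handed substrate | solid reagent | remark | time |
|---|---|---|---|---|---|
| winter | 5 mM | 5 mM | 11 mM | the very flask that is asked about, followed so far |  |
| noon | 5 mM | 5 mM | 5.5 mM | run made earlier |  |
| flask | 5.0 mM | 5.0 mM | 11.0 mM |  | 20 min |

winter run (percent of the left-handed substrate and right-handed substrate together charged)

| time / s | left-handed substrate / % | right-handed substrate / % | left-handed product / % |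
|---|---|---|---|
| 10.0 | 38 | 43 | 2 |
| 20.0 | 38 | 43 | 3 |
| 30.0 | 40 | 42 | 0 |
| 50.0 | 40 | 43 | 2 |
| 80.0 | 38 | 43 | 3 |
| 90.0 | 36 | 38 | 4 |

noon run (percent of the left-handed substrate and right-handed substrate together charged)

| time / min | left-handed substrate / % | right-handed substrate / % | left-handed product / % |
|---|---|---|---|
| 0.667 | 41 | 44 | 3 |
| 1.00 | 42 | 43 | 5 |
| 2.00 | 40 | 39 | 0 |
| 3.00 | 38 | 35 | 7 |
| 5.00 | 35 | 34 | 16 |
| 8.00 | 26 | 29 | 27 |

(scatter of a reading: 2 percentage points)

- part of the left-handed substrate and right-handed substrate charged together that has reacted at 20 min
- excess of left-handed product over right-handed product in the product at 20 min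
- excess of right-handed substrate over left-handed substrate among what is left of the two at 20 min

- coupling partner is single-handed; left-handed substrate and right-handed substrate are mirror images of each other, charged as a racemate, each of them at the stated concentration
- solid, in amounts per volume of the solution: solid reagent
- at the start none of the solid reagent is in solution
- what has gone into achiral form counts as reacted
- an excess is below zero if the other one leads
- the handed part of coupling partner does not stay in what it makes, so the products of the two hands are mirror images too

**Question reversed.** The opposite outcome, substrate stranded for want of reagent, needs less solid than the two substrates together. I therefore took the reagent ceiling, the share of the substrates that the solid can turn into product at one reagent per substrate: c(solid reagent) over both substrate charges, 110%. Noon stood on the short side at 55.0%, but this flask held more solid than substrate, with a surplus of 1.00 mM, so I took the substrates as the limiting reagent. The ceiling gave no speed.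

**The forecast.** It gave c 90% (72% to 99%), eP 70% (40% to 93%) and eS 4% (−3% to 20%), holding that “most material should be converted”.

**The result.** The flask gave c 84.6%, eP 26.2% and eS 0.0770%.

    coupling partner + left-handed substrate → left-handed product (k = 2.40 M⁻¹ s⁻¹)
    coupling partner + right-handed substrate → right-handed product (k = 1.40 M⁻¹ s⁻¹)
    left-handed substrate ⇌ achiral form (K = 0.360, k = 0.590 s⁻¹)
    right-handed substrate ⇌ achiral form (K = 0.360, k = 0.590 s⁻¹)
    solid reagent ⇌ coupling partner, rate k5*(cs5 - [coupling partner]) while solid is left; crystals form when [coupling partner] > cs5 (solubility = 2.50 mM, k = 0.00620 s⁻¹)
    coupling partner ⇌ dormant form (K = 1.80, k = 0.00550 s⁻¹)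
    coupling partner → decomposition product (k = 2.70 × 10⁻⁵ s⁻¹)

**The parting.** We parted most on eP: at 7.87 min the coupling partner went to left-handed product 1.7 times as fast as to right-handed product, which is an excess of 26.3%, while right-handed substrate went to product at 0.0019 of its forward rate into achiral form. Against the ceiling of 110%, products stood at 81.9% after 20.0 min and >99.9% after 200 min, with 1.00 mM of reagent forms over.

**Neighbour flask.** In the neighbour flask with 6.6 mM of solid, the ceiling scales down from 110% to 66.0%; the computed products there stood at 59.4% after 20 min, with c 65.6%, which counts 6.20% of achiral form.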